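The route rests on cutting the C2–C3 bond of ring C (the pyranone ring O1–C2–C3–C4–C4a–C8a). The key step is an enantioselective intramolecular rhodium-carbene C–H insertion: a diazomethyl ketone on ring A generates a carbene at C3 that inserts into a C2–H bond of the benzylic ether on O1, closing ring C and setting C2 in one operation. It exploits that C2 is flanked by O1 and by ring B, whose 4'-methoxy group makes the C2–H bonds hydridic. The precursor is a 2-(arylmethoxy)-6-silyloxyaryl diazomethyl ketone whose prenyl group was placed by a para Claisen–Cope shift; the 3-OH follows by enolate oxidation trans to ring B.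

Key step: step 8

Assumption: the sense of induction of the chiral dirhodium catalyst at C2 cannot be assigned with certainty for this substrate; Rh2(PTTL)4 is used as the enantiomer that favours the 2S product.

Abbreviation: TIPS = triisopropylsilyl.

Step 1
Reactants: 1 isovanillin (3-hydroxy-4-methoxybenzaldehyde)
Product: 2 4-methoxy-3-(triisopropylsilyloxy)benzaldehyde
Conditions: TIPSCl, imidazole, DMF, rt
Reagents that add atoms: chlorotriisopropylsilane (TIPSCl), CC(C)[Si](Cl)(C(C)C)C(C)C
Why: Imidazole-promoted silylation of the only OH group gives a bulky aryl silyl ether that should survive base, hydride, heat and carbene chemistry and offers no C–H bond activated towards the later rhodium carbene.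

Step 2
Reactants: 2 4-methoxy-3-(triisopropylsilyloxy)benzaldehyde
Product: 3 [4-methoxy-3-(triisopropylsilyloxy)phenyl]methanol
Conditions: NaBH4, MeOH, 0 °C
Reagents that add atoms: none
Why: Borohydride reduction of the aldehyde to the primary benzylic alcohol, with the aryl silyl ether stable in cold methanol.

Step 3
Reactants: 4 1-(2,6-dihydroxy-4-methoxyphenyl)ethanone; 3 [4-methoxy-3-(triisopropylsilyloxy)phenyl]methanol
Product: 5 1-[2-hydroxy-4-methoxy-6-{[4-methoxy-3-(triisopropylsilyloxy)benzyl]oxy}phenyl]ethanone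
Conditions: PPh3, DIAD, THF, 0 °C to rt
Reagents that add atoms: none
Why: Mitsunobu etherification in which one of the two symmetry-equivalent, acidic phenols of 4 displaces the activated primary benzylic alcohol; the remaining OH, now chelated to the acetyl group, should react much more slowly, so the mono-ether is expected.

Step 4
Reactants: 5 1-[2-hydroxy-4-methoxy-6-{[4-methoxy-3-(triisopropylsilyloxy)benzyl]oxy}phenyl]ethanone
Product: 6 1-[4-methoxy-2-{[4-methoxy-3-(triisopropylsilyloxy)benzyl]oxy}-6-(3-methylbut-2-enyloxy)phenyl]ethanone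
Conditions: prenyl bromide, K2CO3, acetone, reflux
Reagents that add atoms: prenyl bromide (1-bromo-3-methylbut-2-ene), CC(C)=CCBr
Why: Williamson O-alkylation (SN2) of the remaining phenoxide with the reactive allylic bromide puts the prenyl group on the oxygen that becomes O5.

Step 5
Reactants: 6 1-[4-methoxy-2-{[4-methoxy-3-(triisopropylsilyloxy)benzyl]oxy}-6-(3-methylbut-2-enyloxy)phenyl]ethanone
Product: 9 1-[6-hydroxy-4-methoxy-2-{[4-methoxy-3-(triisopropylsilyloxy)benzyl]oxy}-3-(3-methylbut-2-enyl)phenyl]ethanone, via ortho-dienone 7 (not isolated), via para-dienone 8 (not isolated)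
Conditions: Eu(fod)3 [tris(6,6,7,7,8,8,8-heptafluoro-2,2-dimethyloctane-3,5-dionato)europium] (10 mol%), NaHCO3, PhCl, 85 °C
Reagents that add atoms: none
Why: Domino aromatic Claisen/Cope rearrangement: the europium-assisted [3,3] shift gives ortho-dienone 7 with a 1,1-dimethylallyl group, a second [3,3] (Cope) shift carries it with allylic inversion to the para carbon as a normal prenyl group (8), and tautomerisation gives the phenol, so the prenyl group ends between the benzyloxy and methoxy groups (future C8) and the free OH is the future 5-OH.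

Step 6
Reactants: 9 1-[6-hydroxy-4-methoxy-2-{[4-methoxy-3-(triisopropylsilyloxy)benzyl]oxy}-3-(3-methylbut-2-enyl)phenyl]ethanone
Product: 10 1-[4-methoxy-2-{[4-methoxy-3-(triisopropylsilyloxy)benzyl]oxy}-3-(3-methylbut-2-enyl)-6-(triisopropylsilyloxy)phenyl]ethanone
Conditions: TIPSOTf, 2,6-lutidine, CH2Cl2, −78 to 0 °C
Reagents that add atoms: triisopropylsilyl trifluoromethanesulfonate (TIPSOTf), CC(C)[Si](OS(=O)(=O)C(F)(F)F)(C(C)C)C(C)C
Why: The reactive silyl triflate silylates the chelated phenol, which must be masked by a bulky, weakly nucleophilic group without activated C–H bonds because a free OH would undergo O–H insertion with the carbene of step 8.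

Step 7
Reactants: 10 1-[4-methoxy-2-{[4-methoxy-3-(triisopropylsilyloxy)benzyl]oxy}-3-(3-methylbut-2-enyl)-6-(triisopropylsilyloxy)phenyl]ethanone
Product: 12 2-diazo-1-[4-methoxy-2-{[4-methoxy-3-(triisopropylsilyloxy)benzyl]oxy}-3-(3-methylbut-2-enyl)-6-(triisopropylsilyloxy)phenyl]ethanone, via trifluoroacetyl ketone 11 (not isolated)
Conditions: LiN(SiMe3)2, THF, −78 °C; CF3CO2CH2CF3; aq. HCl work-up; then MsN3, Et3N, H2O, MeCN, rt
Reagents that add atoms: methanesulfonyl azide (MsN3), CS(=O)(=O)N=[N+]=[N-]; 2,2,2-trifluoroethyl trifluoroacetate, O=C(OCC(F)(F)F)C(F)(F)F (its trifluoroacetyl group is carried only by 11 and is lost again)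
Why: Detrifluoroacetylative diazo transfer: the lithium enolate of the methyl ketone is C-acylated to the 1,3-diketone 11, which is acidic enough to accept the diazo group from the sulfonyl azide and then loses the trifluoroacetyl group as an N-acylsulfonamide, a sequence that works where direct diazo transfer to a simple ketone does not.

Step 8
Reactants: 12 2-diazo-1-[4-methoxy-2-{[4-methoxy-3-(triisopropylsilyloxy)benzyl]oxy}-3-(3-methylbut-2-enyl)-6-(triisopropylsilyloxy)phenyl]ethanone
Product: 13 (2S)-7-methoxy-2-[4-methoxy-3-(triisopropylsilyloxy)phenyl]-8-(3-methylbut-2-enyl)-5-(triisopropylsilyloxy)chroman-4-one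
Conditions: dirhodium tetrakis[N-phthaloyl-tert-leucinate], Rh2(PTTL)4 (1 mol%, whichever enantiomer gives (2S)-13), CH2Cl2, slow addition of 12, −20 °C to rt
Reagents that add atoms: none
Why: The diazo ketone loses N2 on the divalent rhodium dimer to give an electrophilic rhodium carbene at C3, which inserts through a concerted, hydride-transfer-like three-centre transition state into one C2–H bond of the O1–CH2–aryl group (intramolecular carbene C–H insertion). The closest known reaction type is the chiral dirhodium carboxylate-catalysed cyclisation of 2-alkoxyaryl alpha-diazoketones to 2-substituted chroman-4-ones. Ring C (O1, C2, C3, C4, C4a, C8a) closes by 1,6-insertion, the only activated C–H bonds within reach of the carbene being those at C2. The C2 stereocentre is set by the chiral carboxylate ligands, which differentiate the two enantiotopic benzylic hydrogens (insertion with retention), the catalyst antipode being chosen as stated in the assumption so that the 2S product results. The step needs C–H insertion to win over oxonium ylide formation at O1 with Stevens benzyl shift, over cyclopropanation of the prenyl alkene or of ring B and over attack at the silyl ether oxygen; this should be secured by the doubly activated C2–H bonds (alpha to O1 and benzylic to the para-methoxy ring B), by the crowding of O1 between the prenyl and acyl groups, by the distance of the prenyl alkene and by the bulky, weakly basic O-TIPS group that carries no reactive C–H bond.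

Step 9
Reactants: 13 (2S)-7-methoxy-2-[4-methoxy-3-(triisopropylsilyloxy)phenyl]-8-(3-methylbut-2-enyl)-5-(triisopropylsilyloxy)chroman-4-one
Product: 14 (2R,3R)-3-hydroxy-7-methoxy-2-[4-methoxy-3-(triisopropylsilyloxy)phenyl]-8-(3-methylbut-2-enyl)-5-(triisopropylsilyloxy)chroman-4-one
Conditions: KN(SiMe3)2, THF, −78 °C; 3-phenyl-2-(phenylsulfonyl)oxaziridine, −78 °C; AcOH quench at −78 °C
Reagents that add atoms: 3-phenyl-2-(phenylsulfonyl)oxaziridine, O=S(=O)(N1OC1c1ccccc1)c1ccccc1
Why: Enolate oxidation with an N-sulfonyloxaziridine, which should not epoxidise the prenyl alkene, delivers oxygen to C3 on the face opposite to the C2 aryl group to give the 2,3-trans (diequatorial, also thermodynamically preferred) isomer, C2 being unchanged in space although its descriptor becomes R because C3 now outranks the aryl carbon, and the cold acidic quench limits ring opening by beta-elimination.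

Step 10
Reactants: 14 (2R,3R)-3-hydroxy-7-methoxy-2-[4-methoxy-3-(triisopropylsilyloxy)phenyl]-8-(3-methylbut-2-enyl)-5-(triisopropylsilyloxy)chroman-4-one
Product: 15 (2R,3R)-3,5-dihydroxy-2-(3-hydroxy-4-methoxyphenyl)-7-methoxy-8-(3-methylbut-2-enyl)chroman-4-one (CNP0302743.1)
Conditions: Bu4NF, AcOH, THF, 0 °C
Reagents that add atoms: none
Why: Fluoride-mediated desilylation cleaves both aryl silyl ethers, the acetic acid buffer protecting the base-sensitive dihydroflavonol from C3 epimerisation and ring opening, while the prenyl group, having no ortho OH, cannot cyclise.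

Compound list
1 | isovanillin (3-hydroxy-4-methoxybenzaldehyde) | COc1ccc(C=O)cc1O | starting material
2 | 4-methoxy-3-(triisopropylsilyloxy)benzaldehyde | COc1ccc(C=O)cc1O[Si](C(C)C)(C(C)C)C(C)C | intermediate
3 | [4-methoxy-3-(triisopropylsilyloxy)phenyl]methanol | COc1ccc(CO)cc1O[Si](C(C)C)(C(C)C)C(C)C | intermediate
4 | 1-(2,6-dihydroxy-4-methoxyphenyl)ethanone | CC(=O)c1c(O)cc(OC)cc1O | starting material
5 | 1-[2-hydroxy-4-methoxy-6-{[4-methoxy-3-(triisopropylsilyloxy)benzyl]oxy}phenyl]ethanone | CC(=O)c1c(O)cc(OC)cc1OCc1ccc(OC)c(O[Si](C(C)C)(C(C)C)C(C)C)c1 | intermediate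
6 | 1-[4-methoxy-2-{[4-methoxy-3-(triisopropylsilyloxy)benzyl]oxy}-6-(3-methylbut-2-enyloxy)phenyl]ethanone | CC(=O)c1c(OCC=C(C)C)cc(OC)cc1OCc1ccc(OC)c(O[Si](C(C)C)(C(C)C)C(C)C)c1 | intermediate
7 | ortho-dienone: 2-acetyl-5-methoxy-3-{[4-methoxy-3-(triisopropylsilyloxy)benzyl]oxy}-6-(2-methylbut-3-en-2-yl)cyclohexa-2,4-dien-1-one (racemic) | CC(=O)C1=C(OCc2ccc(OC)c(O[Si](C(C)C)(C(C)C)C(C)C)c2)C=C(OC)C(C(C)(C)C=C)C1=O | intermediate (not isolated)
8 | para-dienone: 2-acetyl-5-methoxy-3-{[4-methoxy-3-(triisopropylsilyloxy)benzyl]oxy}-4-(3-methylbut-2-enyl)cyclohexa-2,5-dien-1-one (racemic) | CC(=O)C1=C(OCc2ccc(OC)c(O[Si](C(C)C)(C(C)C)C(C)C)c2)C(CC=C(C)C)C(OC)=CC1=O | intermediate (not isolated)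
9 | 1-[6-hydroxy-4-methoxy-2-{[4-methoxy-3-(triisopropylsilyloxy)benzyl]oxy}-3-(3-methylbut-2-enyl)phenyl]ethanone | CC(=O)c1c(O)cc(OC)c(CC=C(C)C)c1OCc1ccc(OC)c(O[Si](C(C)C)(C(C)C)C(C)C)c1 | intermediate
10 | 1-[4-methoxy-2-{[4-methoxy-3-(triisopropylsilyloxy)benzyl]oxy}-3-(3-methylbut-2-enyl)-6-(triisopropylsilyloxy)phenyl]ethanone | CC(=O)c1c(O[Si](C(C)C)(C(C)C)C(C)C)cc(OC)c(CC=C(C)C)c1OCc1ccc(OC)c(O[Si](C(C)C)(C(C)C)C(C)C)c1 | intermediate
11 | trifluoroacetyl ketone: 4,4,4-trifluoro-1-[4-methoxy-2-{[4-methoxy-3-(triisopropylsilyloxy)benzyl]oxy}-3-(3-methylbut-2-enyl)-6-(triisopropylsilyloxy)phenyl]butane-1,3-dione | O=C(CC(=O)C(F)(F)F)c1c(O[Si](C(C)C)(C(C)C)C(C)C)cc(OC)c(CC=C(C)C)c1OCc1ccc(OC)c(O[Si](C(C)C)(C(C)C)C(C)C)c1 | intermediate (not isolated)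
12 | 2-diazo-1-[4-methoxy-2-{[4-methoxy-3-(triisopropylsilyloxy)benzyl]oxy}-3-(3-methylbut-2-enyl)-6-(triisopropylsilyloxy)phenyl]ethanone | [N-]=[N+]=CC(=O)c1c(O[Si](C(C)C)(C(C)C)C(C)C)cc(OC)c(CC=C(C)C)c1OCc1ccc(OC)c(O[Si](C(C)C)(C(C)C)C(C)C)c1 | intermediate
13 | (2S)-7-methoxy-2-[4-methoxy-3-(triisopropylsilyloxy)phenyl]-8-(3-methylbut-2-enyl)-5-(triisopropylsilyloxy)chroman-4-one | COc1ccc([C@H]2Oc3c(CC=C(C)C)c(OC)cc(O[Si](C(C)C)(C(C)C)C(C)C)c3C(=O)C2)cc1O[Si](C(C)C)(C(C)C)C(C)C | intermediate
14 | (2R,3R)-3-hydroxy-7-methoxy-2-[4-methoxy-3-(triisopropylsilyloxy)phenyl]-8-(3-methylbut-2-enyl)-5-(triisopropylsilyloxy)chroman-4-one | COc1ccc([C@H]2Oc3c(CC=C(C)C)c(OC)cc(O[Si](C(C)C)(C(C)C)C(C)C)c3C(=O)[C@@H]2O)cc1O[Si](C(C)C)(C(C)C)C(C)C | intermediate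
15 | (2R,3R)-3,5-dihydroxy-2-(3-hydroxy-4-methoxyphenyl)-7-methoxy-8-(3-methylbut-2-enyl)chroman-4-one | COc1ccc([C@H]2Oc3c(CC=C(C)C)c(OC)cc(O)c3C(=O)[C@@H]2O)cc1O | target

Total step count: 10. Longest linear sequence: 10 steps (1 to 15; acetophenone 4 enters at step 3).

Steps most likely to fail

Step 8. The carbene may be diverted by oxonium ylide formation at O1 followed by a [1,2]-benzyl (Stevens) shift, or the two enantiotopic C2–H bonds may be poorly differentiated. The fallback sets out from 10 and comes back to the route at 13, and still closes ring C through the C2–C3 bond, but by a polar oxidative pathway. O-Acetylation of the potassium enolate of 10 (KN(SiMe3)2, then Ac2O, THF, −78 °C) should give the enol acetate 1-[4-methoxy-2-{[4-methoxy-3-(triisopropylsilyloxy)benzyl]oxy}-3-(3-methylbut-2-enyl)-6-(triisopropylsilyloxy)phenyl]ethenyl acetate F1. DDQ (2,6-dichloropyridine, LiClO4, 4 Å molecular sieves, 1,2-dichloroethane, rt) should then abstract hydride from the para-methoxybenzylic O1–CH2 group, and the aryl-stabilised oxocarbenium ion should be captured at C2 by the enol acetate carbon (oxidative C–H cyclisation) with loss of the acetyl group, giving the racemic flavanone rac-7-methoxy-2-[4-methoxy-3-(triisopropylsilyloxy)phenyl]-8-(3-methylbut-2-enyl)-5-(triisopropylsilyloxy)chroman-4-one F2. Kinetic resolution by asymmetric transfer hydrogenation (Cp*RhCl[(R,R)-TsDPEN], HCO2H/Et3N, EtOAc, rt, stopped near half conversion) is expected, by analogy with the usual sense of induction for aryl ketones, to reduce the 2R enantiomer to the cis-alcohol (2R,4R)-7-methoxy-2-[4-methoxy-3-(triisopropylsilyloxy)phenyl]-8-(3-methylbut-2-enyl)-5-(triisopropylsilyloxy)chroman-4-ol F3 and to leave 13, which is separated by chromatography.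

Step 9. The potassium enolate may undergo beta-elimination of the O1 aryloxide (ring opening to the chalcone and loss of the C2 configuration) or O-to-O silyl migration from O5 before it is oxidised. The fallback sets out from 13 and comes back at 14, avoiding a free enolate. Soft enolisation (TMSOTf, Et3N, CH2Cl2, 0 °C) should give the silyl enol ether (2S)-7-methoxy-2-[4-methoxy-3-(triisopropylsilyloxy)phenyl]-8-(3-methylbut-2-enyl)-5-(triisopropylsilyloxy)-4-(trimethylsilyloxy)-2H-chromene F4. Rubottom oxidation with one equivalent of dimethyldioxirane (acetone, −78 °C) should epoxidise the far more electron-rich enol ether in preference to the prenyl alkene, anti to ring B, giving the 3,4-epoxide of F4 with the epoxide oxygen trans to the C2 aryl group, F5. Work-up with dilute citric acid should open F5 with loss of the trimethylsilyl group to give 14.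

Step 5. The ortho-dienone 7 may enolise before the Cope shift, which would leave a 1,1-dimethylallyl group at the carbon ortho to the phenol instead of a prenyl group at the para carbon. The fallback sets out from 4 and comes back at 10, placing the prenyl group before the two oxygens are differentiated. Direct C-prenylation of 4 (prenyl bromide, DBU, THF, 0 °C to rt) is regiochemically unambiguous because both free ring positions are equivalent and should give 1-[2,6-dihydroxy-4-methoxy-3-(3-methylbut-2-enyl)phenyl]ethanone F6. The bulky silyl chloride (TIPSCl, imidazole, DMF) should silylate the less hindered OH, the one not flanked by the prenyl group, giving 1-[2-hydroxy-4-methoxy-3-(3-methylbut-2-enyl)-6-(triisopropylsilyloxy)phenyl]ethanone F7. Mitsunobu etherification of the remaining OH with alcohol 3 (PPh3, DIAD, THF) then gives 10.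

Further compounds
F1 | step 8 | 1-[4-methoxy-2-{[4-methoxy-3-(triisopropylsilyloxy)benzyl]oxy}-3-(3-methylbut-2-enyl)-6-(triisopropylsilyloxy)phenyl]ethenyl acetate | CC(=O)OC(=C)c1c(O[Si](C(C)C)(C(C)C)C(C)C)cc(OC)c(CC=C(C)C)c1OCc1ccc(OC)c(O[Si](C(C)C)(C(C)C)C(C)C)c1
F2 | step 8 | rac-7-methoxy-2-[4-methoxy-3-(triisopropylsilyloxy)phenyl]-8-(3-methylbut-2-enyl)-5-(triisopropylsilyloxy)chroman-4-one | COc1ccc(C2Oc3c(CC=C(C)C)c(OC)cc(O[Si](C(C)C)(C(C)C)C(C)C)c3C(=O)C2)cc1O[Si](C(C)C)(C(C)C)C(C)C
F3 | step 8 | (2R,4R)-7-methoxy-2-[4-methoxy-3-(triisopropylsilyloxy)phenyl]-8-(3-methylbut-2-enyl)-5-(triisopropylsilyloxy)chroman-4-ol | COc1ccc([C@@H]2Oc3c(CC=C(C)C)c(OC)cc(O[Si](C(C)C)(C(C)C)C(C)C)c3[C@H](O)C2)cc1O[Si](C(C)C)(C(C)C)C(C)C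
F4 | step 9 | (2S)-7-methoxy-2-[4-methoxy-3-(triisopropylsilyloxy)phenyl]-8-(3-methylbut-2-enyl)-5-(triisopropylsilyloxy)-4-(trimethylsilyloxy)-2H-chromene | COc1ccc([C@H]2Oc3c(CC=C(C)C)c(OC)cc(O[Si](C(C)C)(C(C)C)C(C)C)c3C(O[Si](C)(C)C)=C2)cc1O[Si](C(C)C)(C(C)C)C(C)C
F5 | step 9 | 3,4-epoxide of F4 with the epoxide oxygen trans to the C2 aryl group (3,4-epoxy-4-trimethylsilyloxy flavan) | COc1ccc([C@H]2Oc3c(CC=C(C)C)c(OC)cc(O[Si](C(C)C)(C(C)C)C(C)C)c3[C@]4(O[Si](C)(C)C)O[C@H]24)cc1O[Si](C(C)C)(C(C)C)C(C)C
F6 | step 5 | 1-[2,6-dihydroxy-4-methoxy-3-(3-methylbut-2-enyl)phenyl]ethanone | CC(=O)c1c(O)cc(OC)c(CC=C(C)C)c1O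
F7 | step 5 | 1-[2-hydroxy-4-methoxy-3-(3-methylbut-2-enyl)-6-(triisopropylsilyloxy)phenyl]ethanone | CC(=O)c1c(O[Si](C(C)C)(C(C)C)C(C)C)cc(OC)c(CC=C(C)C)c1O
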